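**Strategy.** Ring A is disconnected across C1–C10 and C4–C5, so the whole decalin core arises from one enantioselective Diels–Alder reaction between 2,6-dimethyl-1,4-benzoquinone (which already holds C5–C10, CH3-17, CH3-20 and the C9 carbonyl) and the silyl ether of (E)-2-methylpenta-2,4-dien-1-ol (C1–C4, CH3-19 and the oxygenated C18). In one operation this step closes ring A and sets the contiguous triad C4 (quaternary), C5 and C10 (quaternary), the feature of the target it exploits. The C9 carbonyl then serves as the anchor for the chiral-pool side chain (Negishi coupling of its enol triflate), and a syn hydroboration installs the C8 alcohol and C9 hydrogen.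

Key step: step 4

Remark 1: labdane locants are used for all decalin compounds (ring A = C1–C5 and C10; ring B = C5–C10; CH3-17 on C8; C18 = oxygen-bearing carbon on C4, trans to CH3-20; CH3-19 on C4; CH3-20 on C10; side chain C11–C15 with CH3-16 on C13). The target is read as (4S,5S,8S,9S,10R,13S).

Remark 2: the (S)-oxazaborolidine is the enantiomer expected from the usual α-C–H···O binding model to expose the required quinone face; the (R)-antipode is equally available and would be used if a first run showed the opposite sense.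

Step 1
Reactants: 1 acrolein; 2 ethyl 2-(triphenylphosphoranylidene)propanoate
Product: 3 ethyl (2E)-2-methylpenta-2,4-dienoate
Conditions: CH2Cl2, 0 °C to rt
Reagents that add atoms: none
Why: Wittig olefination with a stabilised α-branched ylide should give the (E)-enoate (ester trans to the vinyl group), which fixes the geometry that later puts the CH2O group outside and the methyl inside on the diene terminus.

Step 2
Reactants: 3 ethyl (2E)-2-methylpenta-2,4-dienoate
Product: 4 (2E)-2-methylpenta-2,4-dien-1-ol
Conditions: i-Bu2AlH, CH2Cl2, −78 °C; aq. potassium sodium tartrate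
Reagents that add atoms: none
Why: Hydride reduction of the ester with i-Bu2AlH is a clean 1,2-reduction that should leave the diene and its geometry untouched.

Step 3
Reactants: 4 (2E)-2-methylpenta-2,4-dien-1-ol
Product: 5 tert-butyldimethyl{[(2E)-2-methylpenta-2,4-dien-1-yl]oxy}silane
Conditions: TBSCl, imidazole, CH2Cl2, 0 °C to rt
Reagents that add atoms: tert-butyldimethylsilyl chloride, CC(C)(C)[Si](C)(C)Cl
Why: Imidazole-promoted silyl ether formation masks the primary alcohol as a bulky, weakly Lewis-basic ether that should tolerate the cationic boron catalyst.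

Step 4
Reactants: 5 tert-butyldimethyl{[(2E)-2-methylpenta-2,4-dien-1-yl]oxy}silane; 6 2,6-dimethyl-1,4-benzoquinone
Product: 7 cis-fused enedione adduct (4aS,5S,8aR)-5-{[(tert-butyldimethylsilyl)oxy]methyl}-2,5,8a-trimethyl-4a,5,8,8a-tetrahydronaphthalene-1,4-dione
Conditions: (S)-1-(2-methylphenyl)-3,3-diphenyltetrahydro-1H,3H-pyrrolo[1,2-c][1,3,2]oxazaborole (20 mol %), HNTf2 (18 mol %), CH2Cl2, −78 to −40 °C, 1.5 equiv of 5; Et3N quench
Reagents that add atoms: none
Why: The N-protonated oxazaborolidine binds the quinone at the carbonyl flanked by two C–H (future C6), as in the established oxazaborolidinium-catalysed quinone Diels–Alder reaction, which is the closest known reaction type; this places the largest LUMO coefficient on the methyl-bearing carbon (future C10). The free diene terminus C1 bonds to C10 slightly ahead of C4–C5 in a concerted, asynchronous [4πs+2πs] cycloaddition, and ring A is closed by this intermolecular suprafacial annulation (two σ bonds formed on one face of the dienophile), not by a stepwise cyclisation. C10 and C5 are set together by cis addition to the C=C face left open by the aryl group of the catalyst (catalyst control), and C4 is set relative to them by endo approach combined with the (E) geometry of the diene, which leaves the outside CH2OTBS anti and the inside CH3-19 syn to CH3-20. The step needs regio-, endo and facial selectivity: regiocontrol comes from binding at the unhindered carbonyl and from pairing the substituted terminus C4 with the unsubstituted C5, while the two quinone C=C are symmetry-equivalent so no site selection is required. The inside methyl disfavours the s-cis diene and slows the addition, which the cationic activation of the quinone, the low temperature and the excess of diene are meant to offset.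

Step 5
Reactants: 7 cis-fused enedione adduct
Product: 9 trans-fused saturated 6,9-dione, via cis-fused saturated 6,9-dione 8 (not isolated)
Conditions: H2 (1 atm), Pd/C, THF, rt; filter; NaOMe (cat.), MeOH, rt
Reagents that add atoms: none
Why: Heterogeneous hydrogenation saturates the ring A alkene and the electron-poor C7=C8 bond, and methoxide-mediated epimerisation then equilibrates the two enolisable centres (C5 next to the C6 ketone, C8 next to the C9 ketone) to the trans-decalin with H-5 trans to CH3-20 and an equatorial CH3-17, while quaternary C4 and C10 cannot change.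

Step 6
Reactants: 9 trans-fused saturated 6,9-dione
Product: 10 C6 mono-tosylhydrazone of 9
Conditions: TsNHNH2 (1.05 equiv), EtOH, 50 °C
Reagents that add atoms: p-toluenesulfonyl hydrazide, Cc1ccc(cc1)S(=O)(=O)NN
Why: Tosylhydrazone condensation is governed by sterics, and the C6 carbonyl (one CH2 neighbour) should react well before the C9 carbonyl, which lies between quaternary C10 and methyl-bearing C8.

Step 7
Reactants: 10 C6 mono-tosylhydrazone of 9
Product: 13 trans-fused 18-(tert-butyldimethylsilyloxy) 9-ketone with C6 as CH2, via N-boryl tosylhydrazide 11 (not isolated), via C6 diazene 12 (not isolated)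
Conditions: catecholborane, CHCl3, 0 °C to rt; NaOAc·3H2O, reflux
Reagents that add atoms: none
Why: In this Caglioti-type tosylhydrazone reduction catecholborane adds hydride to C6 and boron to nitrogen, acetate then expels sulfinate and the diazene loses N2 to leave CH2, under conditions that should spare the hindered C9 ketone and the silyl ether.

Step 8
Reactants: 13 trans-fused 18-(tert-butyldimethylsilyloxy) 9-ketone
Product: 15 C9 enol triflate (C8=C9 alkene), via potassium C8–C9 enolate 14 (not isolated)
Conditions: KN(SiMe3)2, THF, −78 to 0 °C; PhNTf2, −78 °C to rt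
Reagents that add atoms: N-phenylbis(trifluoromethanesulfonimide), O=S(=O)(N(c1ccccc1)S(=O)(=O)C(F)(F)F)C(F)(F)F
Why: The ketone can enolise only towards C8 because C10 is quaternary, so enol triflate formation gives a single tetrasubstituted triflate and erases the C8 centre, which is reset in step 14.

Step 9
Reactants: 16 (R)-5-methoxy-3-methyl-5-oxopentanoic acid
Product: 17 methyl (3R)-5-hydroxy-3-methylpentanoate
Conditions: BH3·SMe2, THF, 0 °C to rt; MeOH
Reagents that add atoms: none
Why: Chemoselective borane reduction takes the carboxylic acid much faster than the ester, so the acid terminus becomes the future C15 alcohol and the stereocentre (future C13) is not touched.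

Step 10
Reactants: 17 methyl (3R)-5-hydroxy-3-methylpentanoate
Product: 18 methyl (3R)-5-[(tert-butyldiphenylsilyl)oxy]-3-methylpentanoate
Conditions: TBDPSCl, imidazole, DMF, 0 °C to rt
Reagents that add atoms: tert-butyldiphenylsilyl chloride, CC(C)(C)[Si](Cl)(c1ccccc1)c1ccccc1
Why: Silyl ether formation directly after work-up forestalls lactonisation and installs a group that outlasts the tert-butyldimethylsilyl ether under acid.

Step 11
Reactants: 18 methyl (3R)-5-[(tert-butyldiphenylsilyl)oxy]-3-methylpentanoate
Product: 19 (3S)-5-[(tert-butyldiphenylsilyl)oxy]-3-methylpentan-1-ol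
Conditions: i-Bu2AlH, CH2Cl2, −78 to 0 °C; aq. potassium sodium tartrate
Reagents that add atoms: none
Why: Ester reduction with i-Bu2AlH gives the primary alcohol (future C11) and leaves the silyl ether alone; the descriptor changes only through CIP priorities.

Step 12
Reactants: 19 (3S)-5-[(tert-butyldiphenylsilyl)oxy]-3-methylpentan-1-ol
Product: 20 tert-butyl{[(3R)-5-iodo-3-methylpentyl]oxy}diphenylsilane
Conditions: I2, PPh3, imidazole, CH2Cl2, 0 °C to rt
Reagents that add atoms: iodine, II
Why: Appel-type iodination converts the primary alcohol to the iodide by SN2 displacement two carbons away from the stereocentre.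

Step 13
Reactants: 20 tert-butyl{[(3R)-5-iodo-3-methylpentyl]oxy}diphenylsilane; 15 C9 enol triflate
Product: 22 (4S,5S,10R,13S)-18-(tert-butyldimethylsilyloxy)-15-(tert-butyldiphenylsilyloxy)labd-8-ene, via alkylzinc iodide 21 (not isolated)
Conditions: Zn dust, LiCl, THF, 40 °C; then 15, Pd(OAc)2 (5 mol %), SPhos (10 mol %), THF/NMP, 50 °C
Reagents that add atoms: none
Why: Zinc insertion into the primary iodide followed by palladium-catalysed Negishi cross-coupling forms the C9–C11 sp2–sp3 bond; cyclohexenyl triflates next to a quaternary carbon are competent partners with a bulky biarylphosphine, and the alkylzinc tolerates both silyl ethers.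

Step 14
Reactants: 22 (4S,5S,10R,13S)-18-(tert-butyldimethylsilyloxy)-15-(tert-butyldiphenylsilyloxy)labd-8-ene
Product: 24 (4S,5S,8S,9S,10R,13S)-18-(tert-butyldimethylsilyloxy)-15-(tert-butyldiphenylsilyloxy)labdan-8-ol, via C8 alkylborane 23 (not isolated)
Conditions: BH3·THF (excess), THF, 0 °C to rt; NaOH, H2O2, 0 to 40 °C
Reagents that add atoms: hydrogen peroxide, OO
Why: Hydroboration–oxidation of a tetrasubstituted cycloalkene is a syn addition (as with 1,2-dimethylcyclohexene): borane should approach the face opposite axial CH3-20 and put boron on C8 (the alkene carbon not next to quaternary C10) and hydrogen on C9, and oxidation with retention then gives the C8 hydroxyl anti to CH3-20, CH3-17 syn to it and the equatorial C9 side chain.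

Step 15
Reactants: 24 (4S,5S,8S,9S,10R,13S)-18-(tert-butyldimethylsilyloxy)-15-(tert-butyldiphenylsilyloxy)labdan-8-ol
Product: 25 (4S,5S,8S,9S,10R,13S)-15-(tert-butyldiphenylsilyloxy)labdane-8,18-diol
Conditions: CSA (cat.), MeOH/CH2Cl2, 0 °C
Reagents that add atoms: none
Why: Acid-catalysed methanolysis (selective desilylation) cleaves a primary tert-butyldimethylsilyl ether far faster than a tert-butyldiphenylsilyl ether, and the tertiary alcohol is inert under these mild conditions.

Step 16
Reactants: 25 (4S,5S,8S,9S,10R,13S)-15-(tert-butyldiphenylsilyloxy)labdane-8,18-diol; 26 angelic acid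
Product: 28 (4S,5S,8S,9S,10R,13S)-15-(tert-butyldiphenylsilyloxy)-8-hydroxylabdan-18-yl (2Z)-2-methylbut-2-enoate, via angelic 2,4,6-trichlorobenzoic anhydride 27 (not isolated)
Conditions: 2,4,6-trichlorobenzoyl chloride, Et3N, toluene, rt; then 25, 75 °C
Reagents that add atoms: none
Why: Yamaguchi-type esterification through the mixed anhydride should acylate only the primary C18 alcohol (the tertiary C8 alcohol is too hindered), and leaving out DMAP avoids isomerisation of the angeloyl group to tigloyl.

Step 17
Reactants: 28 (4S,5S,8S,9S,10R,13S)-15-(tert-butyldiphenylsilyloxy)-8-hydroxylabdan-18-yl (2Z)-2-methylbut-2-enoate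
Product: 29 (4S,5S,8S,9S,10R,13S)-8,15-dihydroxylabdan-18-yl (2Z)-2-methylbut-2-enoate (CNP0150844.1)
Conditions: Bu4NF, AcOH, THF, rt
Reagents that add atoms: none
Why: Buffered fluoride-mediated desilylation frees the C15 alcohol without hydrolysing or isomerising the angelate.

**Compound list**

1 | acrolein | C=CC=O | starting material
2 | ethyl 2-(triphenylphosphoranylidene)propanoate | CCOC(=O)C(C)=P(c1ccccc1)(c1ccccc1)c1ccccc1 | starting material
3 | ethyl (2E)-2-methylpenta-2,4-dienoate | C=C/C=C(\C)C(=O)OCC | intermediate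
4 | (2E)-2-methylpenta-2,4-dien-1-ol | C=C/C=C(\C)CO | intermediate
5 | tert-butyldimethyl{[(2E)-2-methylpenta-2,4-dien-1-yl]oxy}silane | C=C/C=C(\C)CO[Si](C)(C)C(C)(C)C | intermediate
6 | 2,6-dimethyl-1,4-benzoquinone | CC1=CC(=O)C=C(C)C1=O | starting material
7 | cis-fused enedione adduct, (4aS,5S,8aR)-5-{[(tert-butyldimethylsilyl)oxy]methyl}-2,5,8a-trimethyl-4a,5,8,8a-tetrahydronaphthalene-1,4-dione (H-5 and CH3-19 cis to CH3-20, CH2OTBS trans) | CC(C)(C)[Si](C)(C)OC[C@@]1(C)C=CC[C@]2(C)[C@H]1C(=O)C=C(C)C2=O | intermediate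
8 | cis-fused saturated 6,9-dione (C8 epimers; not isolated) | CC(C)(C)[Si](C)(C)OC[C@@]1(C)CCC[C@]2(C)[C@H]1C(=O)CC(C)C2=O | intermediate
9 | trans-fused saturated 6,9-dione (H-5 trans to CH3-20, CH3-19 cis to CH3-20, CH3-17 equatorial and trans to CH3-20) | CC(C)(C)[Si](C)(C)OC[C@@]1(C)CCC[C@]2(C)[C@@H]1C(=O)C[C@H](C)C2=O | intermediate
10 | C6 mono-tosylhydrazone of 9 | CC(C)(C)[Si](C)(C)OC[C@@]1(C)CCC[C@]2(C)[C@@H]1C(=NNS(=O)(=O)c3ccc(C)cc3)C[C@H](C)C2=O | intermediate
11 | N-boryl tosylhydrazide, N-(1,3,2-benzodioxaborol-2-yl) at the C6 nitrogen (not isolated) | CC(C)(C)[Si](C)(C)OC[C@@]1(C)CCC[C@]2(C)[C@@H]1C(N(B3Oc4ccccc4O3)NS(=O)(=O)c3ccc(C)cc3)C[C@H](C)C2=O | intermediate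
12 | C6 diazene (not isolated) | CC(C)(C)[Si](C)(C)OC[C@@]1(C)CCC[C@]2(C)[C@@H]1C(N=N)C[C@H](C)C2=O | intermediate
13 | trans-fused 18-(tert-butyldimethylsilyloxy) 9-ketone with C6 as CH2 (CH3-17 equatorial) | CC(C)(C)[Si](C)(C)OC[C@@]1(C)CCC[C@]2(C)[C@@H]1CC[C@H](C)C2=O | intermediate
14 | potassium C8–C9 enolate of 13 (not isolated) | CC(C)(C)[Si](C)(C)OC[C@@]1(C)CCC[C@]2(C)[C@@H]1CCC(C)=C2[O-].[K+] | intermediate
15 | C9 enol triflate (C8=C9 alkene) | CC(C)(C)[Si](C)(C)OC[C@@]1(C)CCC[C@]2(C)[C@@H]1CCC(C)=C2OS(=O)(=O)C(F)(F)F | intermediate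
16 | (R)-5-methoxy-3-methyl-5-oxopentanoic acid | COC(=O)C[C@H](C)CC(=O)O | starting material
17 | methyl (3R)-5-hydroxy-3-methylpentanoate | COC(=O)C[C@H](C)CCO | intermediate
18 | methyl (3R)-5-[(tert-butyldiphenylsilyl)oxy]-3-methylpentanoate | COC(=O)C[C@H](C)CCO[Si](c1ccccc1)(c1ccccc1)C(C)(C)C | intermediate
19 | (3S)-5-[(tert-butyldiphenylsilyl)oxy]-3-methylpentan-1-ol | OCC[C@H](C)CCO[Si](c1ccccc1)(c1ccccc1)C(C)(C)C | intermediate
20 | tert-butyl{[(3R)-5-iodo-3-methylpentyl]oxy}diphenylsilane | ICC[C@H](C)CCO[Si](c1ccccc1)(c1ccccc1)C(C)(C)C | intermediate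
21 | alkylzinc iodide from 20 (not isolated) | I[Zn]CC[C@H](C)CCO[Si](c1ccccc1)(c1ccccc1)C(C)(C)C | intermediate
22 | (4S,5S,10R,13S)-18-(tert-butyldimethylsilyloxy)-15-(tert-butyldiphenylsilyloxy)labd-8-ene | CC(C)(C)[Si](C)(C)OC[C@@]1(C)CCC[C@]2(C)[C@@H]1CCC(C)=C2CC[C@H](C)CCO[Si](c3ccccc3)(c4ccccc4)C(C)(C)C | intermediate
23 | C8 alkylborane (boron and H-9 on the face opposite CH3-20; not isolated) | CC(C)(C)[Si](C)(C)OC[C@@]1(C)CCC[C@]2(C)[C@@H]1CC[C@](C)(B)[C@H]2CC[C@H](C)CCO[Si](c3ccccc3)(c4ccccc4)C(C)(C)C | intermediate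
24 | (4S,5S,8S,9S,10R,13S)-18-(tert-butyldimethylsilyloxy)-15-(tert-butyldiphenylsilyloxy)labdan-8-ol | CC(C)(C)[Si](C)(C)OC[C@@]1(C)CCC[C@]2(C)[C@@H]1CC[C@](C)(O)[C@H]2CC[C@H](C)CCO[Si](c3ccccc3)(c4ccccc4)C(C)(C)C | intermediate
25 | (4S,5S,8S,9S,10R,13S)-15-(tert-butyldiphenylsilyloxy)labdane-8,18-diol | OC[C@@]1(C)CCC[C@]2(C)[C@@H]1CC[C@](C)(O)[C@H]2CC[C@H](C)CCO[Si](c3ccccc3)(c4ccccc4)C(C)(C)C | intermediate
26 | angelic acid, (2Z)-2-methylbut-2-enoic acid | C/C=C(/C)C(=O)O | starting material
27 | angelic 2,4,6-trichlorobenzoic anhydride (not isolated) | C/C=C(/C)C(=O)OC(=O)c1c(Cl)cc(Cl)cc1Cl | intermediate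
28 | (4S,5S,8S,9S,10R,13S)-15-(tert-butyldiphenylsilyloxy)-8-hydroxylabdan-18-yl (2Z)-2-methylbut-2-enoate | C/C=C(/C)C(=O)OC[C@@]1(C)CCC[C@]2(C)[C@@H]1CC[C@](C)(O)[C@H]2CC[C@H](C)CCO[Si](c3ccccc3)(c4ccccc4)C(C)(C)C | intermediate
29 | (4S,5S,8S,9S,10R,13S)-8,15-dihydroxylabdan-18-yl (2Z)-2-methylbut-2-enoate | C/C=C(/C)C(=O)OC[C@@]1(C)CCC[C@]2(C)[C@@H]1CC[C@](C)(O)[C@H]2CC[C@H](C)CCO | target

**Step count.** Total: 17 steps. Longest linear sequence: 13 steps (steps 1–8 and 13–17); the side-chain branch is steps 9–12.

**Steps most likely to fail**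

1. Step 4 (key step). The inside methyl makes the s-cis diene scarce, so the cycloaddition may be slow enough for acid-induced ionisation or oligomerisation of the diene, or for a stepwise pathway that erodes facial and endo selectivity. Fallback: setting out from 5 and 6, cycloaddition under an achiral Lewis acid that binds the same unhindered carbonyl (BF3·OEt2 or SnCl4, CH2Cl2, −78 °C) would give the racemic cis adduct F1. The conditions of step 5 would carry it through the racemic cis-fused dione F2 to the racemic trans-fused dione F3. Condensation at C6 with (S)-1-amino-2-(methoxymethyl)pyrrolidine would give the hydrazone of the wanted enantiomer F4 beside the diastereomeric hydrazone of the mirror-image dione F5, to be separated by chromatography or crystallisation. Two-phase hydrolysis of F4 with aqueous oxalic acid would return to the route at 9, with at most half of the material.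

2. Step 14. Hydroboration of the hindered tetrasubstituted alkene may be slow, may place part of the boron on C9, or may let boron migrate on warming. Fallback: setting out from 13, its potassium enolate 14 would be oxidised with 2-(phenylsulfonyl)-3-phenyloxaziridine from the face opposite CH3-20 to the 8-hydroxy-9-ketone F6 and silylated (Me3SiOTf, 2,6-lutidine) to the trimethylsilyl ether F7. The side-chain organolithium F8 (from 20 and t-BuLi, Et2O, −78 °C), transmetalated with anhydrous CeCl3, would add to the non-enolisable C9 ketone to give the tertiary alcohol F9. Dehydration with SOCl2/pyridine, which can only take a hydrogen from C11, would give the C9(11) alkene F10, and K2CO3/MeOH would free the allylic alcohol F11. Hydroxyl-directed hydrogenation (H2, [Ir(cod)(PCy3)(py)]PF6, CH2Cl2) would deliver hydrogen to C9 on the face of the C8 hydroxyl and return to the route at 24.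

3. Step 6. Discrimination between the two carbonyl groups may be insufficient (condensation at C9 or bis-hydrazone formation), or condensation at C6, whose α-carbon C5 sits between two quaternary carbons, may stall. Fallback: setting out from 9, kinetic deprotonation of the C7 methylene (LiN(i-Pr)2, 1.05 equiv, THF, −78 °C) would give the lithium C6 enolate F12, trapped with PhNTf2 as the C6 enol triflate F13. Palladium-catalysed formate reduction (Pd(OAc)2, PPh3, Bu3N, HCO2H, DMF, 60 °C) would give the C6–C7 alkene F14, and hydrogenation (H2, Pd/C, EtOAc) would return to the route at 13.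

**Further compounds**

F1 | step 4 | racemic cis adduct (7 with its mirror image; the mirror image is shown) | CC(C)(C)[Si](C)(C)OC[C@]1(C)C=CC[C@@]2(C)[C@@H]1C(=O)C=C(C)C2=O
F2 | step 4 | racemic cis-fused dione (8 with its mirror image; the mirror image is shown) | CC(C)(C)[Si](C)(C)OC[C@]1(C)CCC[C@@]2(C)[C@@H]1C(=O)CC(C)C2=O
F3 | step 4 | racemic trans-fused dione (9 with its mirror image; the mirror image is shown) | CC(C)(C)[Si](C)(C)OC[C@]1(C)CCC[C@@]2(C)[C@H]1C(=O)C[C@@H](C)C2=O
F4 | step 4 | C6 hydrazone of 9 with (S)-1-amino-2-(methoxymethyl)pyrrolidine | CC(C)(C)[Si](C)(C)OC[C@@]1(C)CCC[C@]2(C)[C@@H]1C(=NN3CCC[C@H]3COC)C[C@H](C)C2=O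
F5 | step 4 | C6 hydrazone of the mirror image of 9 with (S)-1-amino-2-(methoxymethyl)pyrrolidine | CC(C)(C)[Si](C)(C)OC[C@]1(C)CCC[C@@]2(C)[C@H]1C(=NN3CCC[C@H]3COC)C[C@@H](C)C2=O
F6 | step 14 | 8-hydroxy-9-ketone (hydroxyl anti to CH3-20) | CC(C)(C)[Si](C)(C)OC[C@@]1(C)CCC[C@]2(C)[C@@H]1CC[C@](C)(O)C2=O
F7 | step 14 | 8-trimethylsilyloxy-9-ketone | CC(C)(C)[Si](C)(C)OC[C@@]1(C)CCC[C@]2(C)[C@@H]1CC[C@](C)(O[Si](C)(C)C)C2=O
F8 | step 14 | side-chain organolithium from 20 | [Li]CC[C@H](C)CCO[Si](c1ccccc1)(c1ccccc1)C(C)(C)C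
F9 | step 14 | C9 tertiary alcohol with 8-trimethylsilyloxy group (C9 configuration open) | CC(C)(C)[Si](C)(C)OC[C@@]1(C)CCC[C@]2(C)[C@@H]1CC[C@](C)(O[Si](C)(C)C)C2(O)CC[C@H](C)CCO[Si](c3ccccc3)(c4ccccc4)C(C)(C)C
F10 | step 14 | C9(11) alkene with 8-trimethylsilyloxy group | CC(C)(C)[Si](C)(C)OC[C@@]1(C)CCC[C@]2(C)[C@@H]1CC[C@](C)(O[Si](C)(C)C)C2=CC[C@H](C)CCO[Si](c3ccccc3)(c4ccccc4)C(C)(C)C
F11 | step 14 | C9(11) alkene with free C8 hydroxyl | CC(C)(C)[Si](C)(C)OC[C@@]1(C)CCC[C@]2(C)[C@@H]1CC[C@](C)(O)C2=CC[C@H](C)CCO[Si](c3ccccc3)(c4ccccc4)C(C)(C)C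
F12 | step 6 | lithium C6 enolate of 9 (C6=C7) | CC(C)(C)[Si](C)(C)OC[C@@]1(C)CCC[C@]2(C)[C@@H]1C([O-])=C[C@H](C)C2=O.[Li+]
F13 | step 6 | C6 enol triflate (C6=C7) of 9 | CC(C)(C)[Si](C)(C)OC[C@@]1(C)CCC[C@]2(C)[C@@H]1C(OS(=O)(=O)C(F)(F)F)=C[C@H](C)C2=O
F14 | step 6 | C6–C7 alkene 9-ketone | CC(C)(C)[Si](C)(C)OC[C@@]1(C)CCC[C@]2(C)[C@@H]1C=C[C@H](C)C2=O
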